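## The problem

The target is a germacrane sesquiterpene lactone; germacrane numbering is used throughout (ring carbons C1–C10, lactone carbons C11–C13, C14 the methyl on C10, C15 the methyl on C4). Its ten-membered carbocycle is bridged by oxygen between C3 and C10 into a 3(2H)-furanone (C10–O–C3=C2–C1=O) and is trans-fused at C7/C8 to an α-methylene-γ-butyrolactone; a Z C4=C5 bond is cross-conjugated with the furanone and O6 carries a (2S,3R)-2,3-dimethyloxirane-2-carboxylate. The ring has four stereocentres: the contiguous triad C6 (R), C7 (R), C8 (S), in which O6, C11 and O8 are all syn on the extended C5–C9 chain, and the isolated quaternary C10 (R). C6 can control C7, and C7 can control C8, if the triad is made on a small ring; C10 is insulated by the C9 methylene and must come from the chiral pool, as must C6, while the two epoxide centres are best set by a reagent and brought in as the acid. The methylene lactone is a Michael acceptor for phosphines, amines and thiolates, the Z dienone isomerises and is deprotonated at its γ-positions by base, the glycidic ester tolerates neither acid nor hydride, and a free C6 hydroxyl next to a C3 ketone would close to a furan. The hardest single task is the strained ten-membered carbocycle with its Z alkene. The opening lies in the furanone ring: C1–C2–C3 is a 1,3-diketone whose C3 oxygen is the enol ether oxygen O10, so the C1–C2 ring bond can be made last, from a C1 thioester and the C2 methylene of a C3 ketone, two atoms that an eleven-membered thiolactone already holds next to each other across sulfur.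

## Retrosynthesis

**Ester C–O bond at O6.** Target 43 is cut into the 6-hydroxy lactone 37 and epoxy acid 41. The glycidic ester is the least robust group and would survive none of the earlier hydride, base or phosphine steps, so it goes on last. Acid 41 is three steps from tiglic acid 38 through alcohol 39 and the reagent-controlled epoxidation to 40. The forward step must acylate a hindered allylic alcohol without touching the methylene lactone.

**Lactone O8–C12 bond.** 37 comes from its PMB ether 36, and 36 from the 2-methylene-1,4-diol 33 by oxidative lactonisation. Carrying the lactone as a diol removes the acrylate that phosphine and base of the key step would attack. With O6 still protected, only O8 can close onto C12, so the 8,12-lactone forms without a 6,12 isomer, and C8 keeps its configuration.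

**Furanone C3–O10 bond.** 33 is the cyclodehydration and desilylation product of the ten-membered 1,3-diketone 30, through the hydroxy diketone 31 and the silylated furanone 32. This exposes the 1,3-diketone. O10 stays silylated until the diketone exists, and O8 is still silylated when O10 closes, so no other hydroxyl competes for C1 or C3.

**C1–C2 bond (key step).** 30 is traced to the eleven-membered keto thiolactone 28, in which sulfur sits between C1 and C2. Any direct C–C closure of the ten-membered ring (Claisen, Reformatsky, olefination) is an end-to-end cyclisation of a strained medium ring. Here the ring is closed beforehand by an easy C–S bond and the C–C bond then forms between neighbours. The forward step needs enolisation at C2 only, removal of sulfur, and an untouched Z alkene.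

**S–C2 bond.** 28 opens to the bromomethyl ketone 26, whose C1 carboxyl is a masked thioacid (S-9-fluorenylmethyl thioester). Closure at S–C2 is preferred over acylation of a C2 thiol at C1, because C1 is flanked by the quaternary C10. The thioester 24 is made from acid 23 before the bromoketone is unveiled, since a free thiol and an α-halo ketone cannot coexist.

**C3–C4 and C4=C5 bonds.** The bromoketone 26 comes from enol ether 25, and 25 from the Z alkenyl iodide 24 by Stille coupling; both steps are mild enough for the thioester. The iodide geometry is set at aldehyde 20 by iodo-Wittig olefination to 21, so the Z alkene is fixed long before the ring exists. C1 is raised to the acid (21 to 22 to 23) only after the last hydride step.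

**Protecting-group pattern.** Aldehyde 20 derives from alcohol 19, and 19 from triol 16 through acetals 17 and 18: the 1,2-diol O5/O6 is tied as a 4-methoxybenzylidene acetal and opened reductively, which puts PMB on O6 and frees C5 for oxidation. Triol 16 is the reduction product of lactone 15, the silyl ether of 14. The 6,12-lactone of 14 thus differentiates O6 from O8 from the moment the triad is made.

**C7–C8 bond.** 14 is cut into bromomethyl butenolide 7 and aldehyde 12. This is the only C–C fragment union and it sets C7 and C8. An acyclic 2-(bromomethyl)acrylate from the same chiral pool would carry the C6 substituent cis to the CH2–metal group and favour the 7,8-syn isomer. The butenolide ring locks C6 trans to it, which gives 7,8-anti, and shields one face, which gives 6,7-trans.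

**Fragments.** 7 comes in four steps from (R)-glyceraldehyde acetonide 1 and methyl acrylate 2 through 3, 5 and 6. Aldehyde 12 comes in three steps from (S)-2-methylglycidol 8 through 9 and 10; the C1 carbon is kept at the alcohol level as a triethylsilyl ether because two hydride steps follow the union.

## Roads not taken

**Alternative 1:** The cut is C6–C7, with the C11=C13 methylene formed in the same event. The thirteen-membered bis-allylic ether A2 (oxygen linking C6 and C13, C7=C11 as a butenolide double bond) would be deprotonated at C6. The [2,3]-Wittig shift then forms C6–C7, releases the C6 alkoxide and the exocyclic methylene, and contracts the ring to A1, which is identical with 37. Its merits are real: a macro-etherification replaces the C–C ring closure, two stereocentres and the methylene lactone appear in one step, and A1 is one acylation from the target, so the route would be markedly shorter than the chosen one. Its weak points lie in the carbanion chemistry. The C8 proton of the butenolide is more acidic than the C6 ether protons and the furanone and dienone are base-sensitive, so regioselective deprotonation is not secured. A [1,2] shift competes. C6 and C7 would be set in a macrocyclic transition state with no reliable control element, and the new C6 alkoxide sits next to the lactone and can translactonise. Against the shorter sequence the chosen plan sets certainty: every stereocentre is fixed on a five-membered ring before any ring closure, and its key step needs only the most acidic proton of the molecule.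

**Alternative 2:** The cut is C2–C3 and C4–C5, a two-carbon insertion of C3–C4 into an eight-membered ring. Irradiation of cyclooctenone A4, which carries a propynyl ether on O10, would join C2 to C3 and C5 to C4; thermal opening of the C2–C5 bond would then give the ten-membered furanone A3. This avoids any macrocyclisation and any sulfur chemistry, builds the furanone and the medium ring together, and A3 needs only desilylation and acylation, so its endgame is shorter than the chosen one. The weak points are structural. The tertiary ynol ether has β-hydrogens and fragments to a ketene on warming. The methylene lactone competes in the photochemistry. A4 itself, an eight-membered ring with four stereocentres and a trans-fused lactone, is no easier to make than the seco chain used here. The chosen plan sets the Z alkene by olefination and the furanone by a dehydration that cannot give another isomer.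

**Alternative 3:** The cut is C8–C9. In aldehyde A6 the furanone is stored as a cyclopropanated siloxyfuran; TiCl4 would activate the C8 aldehyde, the C1–C9 cyclopropane bond would open onto it, and the ten-membered hydroxy malonate A5 would result with the C1 ketone regenerated. It is at least as good as the chosen plan in two respects: ring closure is driven by strain release, and the furanone is present early, so no late acid cyclisation is needed. Its weak points: C8 is created in the macrocyclisation with nothing but a medium-ring transition state to control it. C10 must be set by a face-selective cyclopropanation of a furan instead of coming from the chiral pool. TiCl4 meets an allylic silyl ether at C6 that can ionise. The malonate still needs several steps to become the methylene lactone. The chosen plan forms no stereocentre in either ring-forming step and takes C10 from a commercial epoxide; the price is a longer protecting-group sequence.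

Key step: step 22

## Route

Remark: compounds 3–6 are carried as epimer mixtures at the future C7 and 17–18 at the acetal carbon, since both centres disappear later.

Step 1
Reactants: 1 (R)-glyceraldehyde acetonide; 2 methyl acrylate
Product: 3 Morita–Baylis–Hillman adduct, methyl 2-{[(4R)-2,2-dimethyl-1,3-dioxolan-4-yl](hydroxy)methyl}prop-2-enoate (both carbinol epimers)
Conditions: DABCO (0.5 equiv), 1,4-dioxane/H2O (1:1), rt
Reagents that add atoms: none
Why: Morita–Baylis–Hillman reaction of an acrylate with an α-alkoxy aldehyde. The new carbinol (future C7) becomes sp2 in step 4, so both epimers are used, and the C6 centre of 1 is not involved.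

Step 2
Reactants: 3 Morita–Baylis–Hillman adduct
Product: 5 hydroxy lactone (5R)-4-hydroxy-5-(hydroxymethyl)-3-methylideneoxolan-2-one (both C4 epimers), via triol ester 4 (not isolated)
Conditions: CF3CO2H/H2O (4:1), 0 °C to rt; then evaporation from toluene
Reagents that add atoms: none
Why: Acid-catalysed acetonide hydrolysis followed by lactonisation. The five-membered lactone through O6 should be preferred over the six-membered one through O5, and no bond to C6 is broken.

Step 3
Reactants: 5 hydroxy lactone
Product: 6 lactone pivalate, [(2R)-3-hydroxy-4-methylidene-5-oxooxolan-2-yl]methyl 2,2-dimethylpropanoate (both C3 epimers)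
Conditions: PivCl (1.05 equiv), pyridine, CH2Cl2, −20 to 0 °C
Reagents that add atoms: pivaloyl chloride, CC(C)(C)C(=O)Cl
Why: Selective acylation of the primary hydroxyl by a hindered acid chloride; the secondary allylic hydroxyl is left for step 4.

Step 4
Reactants: 6 lactone pivalate
Product: 7 bromomethyl butenolide, [(2S)-4-(bromomethyl)-5-oxo-2,5-dihydrofuran-2-yl]methyl 2,2-dimethylpropanoate
Conditions: PBr3 (0.4 equiv), Et2O, −10 to 0 °C
Reagents that add atoms: phosphorus tribromide, BrP(Br)Br
Why: Allylic bromination with transposition (SN2′), as for Baylis–Hillman alcohols. It should give the conjugated primary bromide, and both carbinol epimers converge on one compound.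

Step 5
Reactants: 8 (S)-2-methylglycidol
Product: 9 (2R)-2-methylpent-4-ene-1,2-diol
Conditions: vinylmagnesium bromide (3 equiv), CuI (10 mol%), THF, −30 to 0 °C; aq. NH4Cl
Reagents that add atoms: vinylmagnesium bromide, C=C[Mg]Br
Why: Copper-catalysed Grignard opening of an epoxide at its unsubstituted carbon. The quaternary centre (future C10) is not touched; the descriptor changes from S to R only through the priority change.

Step 6
Reactants: 9 (2R)-2-methylpent-4-ene-1,2-diol
Product: 10 bis(triethylsilyl) ether, (4R)-4-methyl-4,5-bis(triethylsilyloxy)pent-1-ene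
Conditions: TESOTf (2.4 equiv), 2,6-lutidine, CH2Cl2, −78 to 0 °C
Reagents that add atoms: triethylsilyl trifluoromethanesulfonate, CC[Si](CC)(CC)OS(=O)(=O)C(F)(F)F
Why: Silylation with a silyl triflate, which is needed for the tertiary hydroxyl (O10). The primary TES ether is the latent C1 aldehyde.

Step 7
Reactants: 10 bis(triethylsilyl) ether
Product: 12 aldehyde (3R)-3-methyl-3,4-bis(triethylsilyloxy)butanal, via ozonide 11 (not isolated)
Conditions: O3, CH2Cl2, −78 °C; then PPh3, −78 °C to rt
Reagents that add atoms: ozone, [O-][O+]=O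
Why: Ozonolysis with reductive work-up of the only alkene present gives the C8 aldehyde.

Step 8
Reactants: 7 bromomethyl butenolide; 12 aldehyde
Product: 14 6,12-lactone C8 alcohol (6S,7R,8S,10R), via allylzinc bromide 13 (not isolated)
Conditions: Zn dust (3 equiv), THF/sat. aq. NH4Cl (2:1), 0 °C to rt
Reagents that add atoms: none
Why: Barbier-type allylation of an aldehyde by a 2-(bromomethyl)butenolide; the allylzinc adds through its γ-carbon C7 in a six-membered chair transition state. The lactone ring holds C6 trans to the CH2Zn group, so C6 is equatorial and the 7,8-anti adduct should result, while approach opposite the pivaloyloxymethyl group sets C7 trans to C6. The aqueous medium protonates the C8 alkoxide at once, which should keep the lactone on O6.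

Step 9
Reactants: 14 6,12-lactone C8 alcohol
Product: 15 6,12-lactone C8 TBS ether (6S,7S,8S,10R)
Conditions: TBSOTf, 2,6-lutidine, CH2Cl2, −78 °C
Reagents that add atoms: tert-butyldimethylsilyl trifluoromethanesulfonate, CC(C)(C)[Si](C)(C)OS(=O)(=O)C(F)(F)F
Why: Silyl triflate protection of a hindered secondary alcohol under non-nucleophilic base. It is done without delay so that O8 cannot translactonise onto C12.

Step 10
Reactants: 15 6,12-lactone C8 TBS ether
Product: 16 C5,C6,C12-triol (6S,7S,8S,10R)
Conditions: i-Bu2AlH (8 equiv), CH2Cl2, −78 to 0 °C; aq. potassium sodium tartrate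
Reagents that add atoms: none
Why: Hydride reduction of an α-methylene-γ-butyrolactone to the 2-methylene-1,4-diol (1,2-addition) with reductive removal of the pivalate in the same operation. Silyl ethers are inert, and no ester-level carbon remains at C1 to be reduced.

Step 11
Reactants: 16 C5,C6,C12-triol
Product: 17 O5,O6 4-methoxybenzylidene acetal (acetal epimers)
Conditions: 4-MeOC6H4CH(OMe)2, PPTS (cat.), CH2Cl2, rt
Reagents that add atoms: 4-methoxybenzaldehyde dimethyl acetal, COC(OC)c1ccc(OC)cc1
Why: Acid-catalysed transacetalisation under thermodynamic control. The 1,2-diol should give the five-membered dioxolane in preference to a seven-membered acetal with O12.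

Step 12
Reactants: 17 O5,O6 4-methoxybenzylidene acetal
Product: 18 acetal C12 TBS ether
Conditions: TBSCl, imidazole, CH2Cl2, 0 °C to rt
Reagents that add atoms: tert-butyldimethylsilyl chloride, CC(C)(C)[Si](C)(C)Cl
Why: Standard silylation of the remaining primary allylic alcohol.

Step 13
Reactants: 18 acetal C12 TBS ether
Product: 19 C5 alcohol with O6 PMB ether (6S,7S,8S,10R)
Conditions: i-Bu2AlH (4 equiv), CH2Cl2, −78 to −10 °C; aq. potassium sodium tartrate
Reagents that add atoms: none
Why: Regioselective reductive opening of a 4-methoxybenzylidene acetal. Aluminium binds the less hindered primary oxygen, so the PMB ether should stay on O6 and the C5 alcohol is freed.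

Step 14
Reactants: 19 C5 alcohol
Product: 20 C5 aldehyde (6S,7S,8S,10R)
Conditions: Dess–Martin periodinane, NaHCO3, CH2Cl2, 0 °C to rt
Reagents that add atoms: none
Why: Dess–Martin oxidation under buffered conditions, which should not epimerise the α-alkoxy aldehyde and leaves the primary TES ether alone.

Step 15
Reactants: 20 C5 aldehyde
Product: 21 (Z)-alkenyl iodide (4Z,6S,7S,8S,10R)
Conditions: EtPPh3I, n-BuLi, THF, rt; I2, −78 °C; NaN(SiMe3)2, −20 °C; then 20, −78 to −20 °C
Reagents that add atoms: ethyltriphenylphosphonium iodide, CC[P+](c1ccccc1)(c1ccccc1)c1ccccc1.[I-]; iodine, II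
Why: Stork–Zhao olefination (Wittig reaction of an α-iodo ylide), which gives (Z)-2-iodoalk-2-enes. Iodine ends cis to C6, the arrangement needed for the Z C4=C5 bond once iodine is replaced by C3.

Step 16
Reactants: 21 (Z)-alkenyl iodide
Product: 22 C1 aldehyde (4Z,6S,7S,8S,10R)
Conditions: (COCl)2, DMSO, CH2Cl2, −78 °C; then 21, −78 to −30 °C; Et3N
Reagents that add atoms: none
Why: Swern oxidation of a primary triethylsilyl ether directly to the aldehyde (oxidative desilylation). The tertiary TES ether cannot be oxidised and TBS ethers do not react.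

Step 17
Reactants: 22 C1 aldehyde
Product: 23 C1 acid (4Z,6S,7S,8S,10R)
Conditions: NaClO2, NaH2PO4, 2-methyl-2-butene, t-BuOH/H2O, 0 °C to rt
Reagents that add atoms: sodium chlorite, [Na+].[O-]Cl=O
Why: Pinnick oxidation; the alkene scavenger takes up hypochlorous acid, so the alkenes and the PMB ether should survive.

Step 18
Reactants: 23 C1 acid
Product: 24 S-(9-fluorenylmethyl) thioester (4Z,6S,7S,8S,10R)
Conditions: 9-fluorenylmethanethiol, EDC·HCl, DMAP (0.2 equiv), CH2Cl2, 0 °C to rt
Reagents that add atoms: 9-fluorenylmethanethiol, SCC1c2ccccc2-c2ccccc12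
Why: Carbodiimide thioesterification (Steglich type). The fluorenylmethyl thioester is a masked thioacid that is released later by β-elimination, without acid or fluoride.

Step 19
Reactants: 24 S-(9-fluorenylmethyl) thioester
Product: 25 2-ethoxydiene (4Z,6R,7S,8S,10R)
Conditions: tributyl(1-ethoxyvinyl)stannane, Pd(PPh3)4 (5 mol%), toluene, 70 °C
Reagents that add atoms: tributyl(1-ethoxyvinyl)stannane, CCOC(=C)[Sn](CCCC)(CCCC)CCCC
Why: Stille coupling of an alkenyl iodide with retention of geometry; it installs C3 and C2 as an enol ether. Without copper or zinc cofactors the hindered tertiary thioester should not add to zerovalent palladium.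

Step 20
Reactants: 25 2-ethoxydiene
Product: 26 bromomethyl ketone (4Z,6R,7S,8S,10R)
Conditions: NBS (1.05 equiv), NaHCO3, THF/H2O (10:1), 0 °C
Reagents that add atoms: N-bromosuccinimide, O=C1CCC(=O)N1Br; water, O
Why: Electrophilic bromination of an enol ether with hydrolysis of the oxocarbenium ion to the α-bromo ketone. The enol ether is far more nucleophilic than the 1,1-disubstituted alkene or the thioester sulfur.

Step 21
Reactants: 26 bromomethyl ketone
Product: 28 eleven-membered keto thiolactone (4Z,6R,7S,8S,10R), via thioacid 27 (not isolated)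
Conditions: DBU (2.5 equiv), MeCN, 1 mM, slow addition of 26, 0 °C to rt
Reagents that add atoms: none
Why: Base-induced β-elimination (E1cB) of the fluorenylmethyl thioester releases the thiocarboxylate, which is alkylated intramolecularly by the α-bromo ketone. Thiocarboxylate S-alkylation is fast enough to close an eleven-membered ring at high dilution, and the hindered C1 carbonyl takes no part in the bond formation.

Step 22
Reactants: 28 eleven-membered keto thiolactone
Product: 30 ten-membered 1,3-diketone (4Z,6R,7S,8S,10R), via thiirane alkoxide 29 (not isolated)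
Conditions: KOtBu (1.1 equiv), PPh3 (2 equiv), THF, −40 °C to rt; aq. NH4Cl
Reagents that add atoms: none
Why: Eschenmoser sulfide contraction. KOtBu removes a proton from C2, the only carbon flanked by the C3 ketone and the acylthio group; the enolate carbon adds to the C1 thioester carbonyl (3-exo-trig) and forms the C1–C2 bond as the thiirane alkoxide 29, which already contains the ten-membered carbocycle. PPh3 attacks sulfur, Ph3P=S leaves and the enolate of the 1,3-diketone remains, so one equivalent of base is consumed and the product is stored as an unreactive enolate. The closest known reaction type is the sulfide contraction of S-(2-oxoalkyl) thioesters to 1,3-dicarbonyl compounds, which has also been used in ring-contracting mode to make medium-ring β-keto lactones. The ten-membered ring is therefore closed by a bond between atoms already held 1,3 across sulfur (eleven to ten), not by an end-to-end cyclisation. No stereocentre is formed: C2 remains a methylene group and C1 becomes sp2. The step needs enolisation at C2 only and retention of the Z C4=C5 geometry: C2 is far more acidic than the γ-positions C15 and C6, no excess base is present, O10 is silylated so it cannot add to C3 and remove the ketone that acidifies C2, and the lactone is present only as silyl ethers, so PPh3 meets no acrylate.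

Step 23
Reactants: 30 ten-membered 1,3-diketone
Product: 33 furanone diol (4Z,6R,7R,8S,10R; O6 PMB), via hydroxy diketone 31 (not isolated), via furanone bis-TBS ether 32 (not isolated)
Conditions: PPTS, MeOH, 0 °C to rt; then HF·pyridine, pyridine/THF, 0 °C to rt
Reagents that add atoms: none
Why: Acid-catalysed methanolysis of the tertiary TES ether and cyclodehydration of the α′-hydroxy 1,3-diketone to the 3(2H)-furanone, then fluoride cleavage of both TBS ethers. The order keeps O8 silylated while O10 closes onto C3, so no other hydroxyl competes; O6 stays as the PMB ether.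

Step 24
Reactants: 33 furanone diol
Product: 36 8,12-lactone PMB ether (4Z,6R,7R,8S,10R), via hydroxy enal 34 (not isolated), via lactol 35 (not isolated)
Conditions: TEMPO (0.2 equiv), PhI(OAc)2 (2.5 equiv), CH2Cl2, rt
Reagents that add atoms: none
Why: Oxidative lactonisation of a 1,4-diol. The primary allylic alcohol is oxidised selectively, the enal is trapped by O8 (the only free hydroxyl) as the lactol and oxidised again. The C8–O bond is never broken, so the trans ring fusion is kept.

Step 25
Reactants: 36 8,12-lactone PMB ether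
Product: 37 6-hydroxy lactone (4Z,6R,7S,8S,10R)
Conditions: DDQ (1.5 equiv), CH2Cl2/pH 7 phosphate buffer, 0 °C to rt
Reagents that add atoms: none
Why: Oxidative cleavage of a 4-methoxybenzyl ether. The buffer keeps the medium neutral so the free C6 hydroxyl does not add to the furanone.

Step 26
Reactants: 38 tiglic acid
Product: 39 tiglyl alcohol, (E)-2-methylbut-2-en-1-ol
Conditions: LiAlH4, Et2O, 0 °C to rt
Reagents that add atoms: none
Why: Hydride reduction of an α,β-unsaturated acid to the allylic alcohol (1,2-reduction) with the E geometry unchanged.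

Step 27
Reactants: 39 tiglyl alcohol
Product: 40 epoxy alcohol, [(2R,3R)-2,3-dimethyloxiran-2-yl]methanol
Conditions: Ti(OiPr)4 (10 mol%), D-(−)-diisopropyl tartrate (12 mol%), t-BuOOH, 4 Å molecular sieves, CH2Cl2, −20 °C
Reagents that add atoms: tert-butyl hydroperoxide, CC(C)(C)OO
Why: Sharpless asymmetric epoxidation. The D-(−)-tartrate should deliver oxygen to the face that gives the (2R,3R) epoxide, and the E alkene fixes the two methyl groups cis.

Step 28
Reactants: 40 epoxy alcohol
Product: 41 epoxy acid, (2S,3R)-2,3-dimethyloxirane-2-carboxylic acid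
Conditions: RuCl3·xH2O (2 mol%), NaIO4 (3 equiv), MeCN/EtOAc/H2O, 0 °C to rt
Reagents that add atoms: water, O; sodium periodate, [Na+].[O-]I(=O)(=O)=O (terminal oxidant that feeds oxygen through RuO4)
Why: Ruthenium tetroxide oxidation of a primary epoxy alcohol to the glycidic acid. No bond at a stereocentre is broken; C2 changes from R to S only because the carboxyl outranks C3.

Step 29
Reactants: 37 6-hydroxy lactone; 41 epoxy acid
Product: 43 target CNP0258430.2, via mixed anhydride 42 (not isolated)
Conditions: 41, 2,4,6-trichlorobenzoyl chloride, Et3N, THF, rt; then 37, DMAP, toluene, rt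
Reagents that add atoms: none
Why: Yamaguchi esterification; the mixed anhydride with DMAP acylates hindered secondary alcohols and couples α,α-disubstituted acids. No stereocentre of either partner is involved.

## Compound list

1 | (R)-glyceraldehyde acetonide, (4R)-2,2-dimethyl-1,3-dioxolane-4-carbaldehyde | CC1(C)OC[C@H](C=O)O1 | starting material
2 | methyl acrylate | C=CC(=O)OC | starting material
3 | methyl 2-{[(4R)-2,2-dimethyl-1,3-dioxolan-4-yl](hydroxy)methyl}prop-2-enoate (both carbinol epimers) | C=C(C(=O)OC)C(O)[C@H]1COC(C)(C)O1 | intermediate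
4 | methyl (4R)-3,4,5-trihydroxy-2-methylidenepentanoate (both C3 epimers) | C=C(C(=O)OC)C(O)[C@H](O)CO | intermediate
5 | (5R)-4-hydroxy-5-(hydroxymethyl)-3-methylideneoxolan-2-one (both C4 epimers) | C=C1C(O)[C@@H](CO)OC1=O | intermediate
6 | [(2R)-3-hydroxy-4-methylidene-5-oxooxolan-2-yl]methyl 2,2-dimethylpropanoate (both C3 epimers) | C=C1C(O)[C@@H](COC(=O)C(C)(C)C)OC1=O | intermediate
7 | [(2S)-4-(bromomethyl)-5-oxo-2,5-dihydrofuran-2-yl]methyl 2,2-dimethylpropanoate | BrCC1=C[C@@H](COC(=O)C(C)(C)C)OC1=O | intermediate
8 | (S)-2-methylglycidol, [(2S)-2-methyloxiran-2-yl]methanol | OC[C@@]1(C)CO1 | starting material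
9 | (2R)-2-methylpent-4-ene-1,2-diol | C=CC[C@@](C)(O)CO | intermediate
10 | (4R)-4-methyl-4,5-bis(triethylsilyloxy)pent-1-ene | C=CC[C@@](C)(O[Si](CC)(CC)CC)CO[Si](CC)(CC)CC | intermediate
11 | ozonide of 10, 3-[(2R)-2-methyl-2,3-bis(triethylsilyloxy)propyl]-1,2,4-trioxolane (ring-carbon epimers) | CC[Si](CC)(CC)OC[C@](C)(O[Si](CC)(CC)CC)CC1OCOO1 | intermediate
12 | (3R)-3-methyl-3,4-bis(triethylsilyloxy)butanal (C8, C9, C10, C14, C1) | O=CC[C@@](C)(O[Si](CC)(CC)CC)CO[Si](CC)(CC)CC | intermediate
13 | {[(5S)-2-oxo-5-(pivaloyloxymethyl)-2,5-dihydrofuran-3-yl]methyl}zinc bromide | Br[Zn]CC1=C[C@@H](COC(=O)C(C)(C)C)OC1=O | intermediate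
14 | [(2S,3R)-3-[(1S,3R)-1-hydroxy-3-methyl-3,4-bis(triethylsilyloxy)butyl]-4-methylidene-5-oxooxolan-2-yl]methyl 2,2-dimethylpropanoate (6S,7R,8S,10R; 6,7-trans on the lactone, 7,8-anti) | C=C1C(=O)O[C@H](COC(=O)C(C)(C)C)[C@H]1[C@@H](O)C[C@@](C)(O[Si](CC)(CC)CC)CO[Si](CC)(CC)CC | intermediate
15 | O8 tert-butyldimethylsilyl ether of 14 (6S,7S,8S,10R) | C=C1C(=O)O[C@H](COC(=O)C(C)(C)C)[C@H]1[C@@H](O[Si](C)(C)C(C)(C)C)C[C@@](C)(O[Si](CC)(CC)CC)CO[Si](CC)(CC)CC | intermediate
16 | seco-chain triol: C5, C6 and C12 hydroxyls free, O8 TBS, O10 and O1 TES (6S,7S,8S,10R) | OC[C@@H](O)[C@H](C(=C)CO)[C@@H](O[Si](C)(C)C(C)(C)C)C[C@@](C)(O[Si](CC)(CC)CC)CO[Si](CC)(CC)CC | intermediate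
17 | O5,O6 4-methoxybenzylidene acetal of 16, C12 hydroxyl free (6S,7S,8S,10R; acetal epimers) | COc1ccc(cc1)C1OC[C@@H](O1)[C@H](C(=C)CO)[C@@H](O[Si](C)(C)C(C)(C)C)C[C@@](C)(O[Si](CC)(CC)CC)CO[Si](CC)(CC)CC | intermediate
18 | O12 TBS ether of 17 (6S,7S,8S,10R; acetal epimers) | COc1ccc(cc1)C1OC[C@@H](O1)[C@H](C(=C)CO[Si](C)(C)C(C)(C)C)[C@@H](O[Si](C)(C)C(C)(C)C)C[C@@](C)(O[Si](CC)(CC)CC)CO[Si](CC)(CC)CC | intermediate
19 | C5 primary alcohol: O6 PMB, O8 and O12 TBS, O10 and O1 TES (6S,7S,8S,10R) | OC[C@@H](OCc1ccc(OC)cc1)[C@H](C(=C)CO[Si](C)(C)C(C)(C)C)[C@@H](O[Si](C)(C)C(C)(C)C)C[C@@](C)(O[Si](CC)(CC)CC)CO[Si](CC)(CC)CC | intermediate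
20 | C5 aldehyde of 19 (6S,7S,8S,10R) | O=C[C@@H](OCc1ccc(OC)cc1)[C@H](C(=C)CO[Si](C)(C)C(C)(C)C)[C@@H](O[Si](C)(C)C(C)(C)C)C[C@@](C)(O[Si](CC)(CC)CC)CO[Si](CC)(CC)CC | intermediate
21 | (Z)-alkenyl iodide: C4 bears iodine and C15, iodine cis to C6; C1 as CH2OTES (4Z,6S,7S,8S,10R) | I/C(C)=C\[C@@H](OCc1ccc(OC)cc1)[C@H](C(=C)CO[Si](C)(C)C(C)(C)C)[C@@H](O[Si](C)(C)C(C)(C)C)C[C@@](C)(O[Si](CC)(CC)CC)CO[Si](CC)(CC)CC | intermediate
22 | C1 aldehyde of the (Z)-alkenyl iodide, O10 TES (4Z,6S,7S,8S,10R) | I/C(C)=C\[C@@H](OCc1ccc(OC)cc1)[C@H](C(=C)CO[Si](C)(C)C(C)(C)C)[C@@H](O[Si](C)(C)C(C)(C)C)C[C@@](C)(O[Si](CC)(CC)CC)C=O | intermediate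
23 | C1 carboxylic acid of the (Z)-alkenyl iodide (4Z,6S,7S,8S,10R) | I/C(C)=C\[C@@H](OCc1ccc(OC)cc1)[C@H](C(=C)CO[Si](C)(C)C(C)(C)C)[C@@H](O[Si](C)(C)C(C)(C)C)C[C@@](C)(O[Si](CC)(CC)CC)C(=O)O | intermediate
24 | C1 S-(9-fluorenylmethyl) thioester of 23 (4Z,6S,7S,8S,10R) | I/C(C)=C\[C@@H](OCc1ccc(OC)cc1)[C@H](C(=C)CO[Si](C)(C)C(C)(C)C)[C@@H](O[Si](C)(C)C(C)(C)C)C[C@@](C)(O[Si](CC)(CC)CC)C(=O)SCC1c2ccccc2-c2ccccc12 | intermediate
25 | 2-ethoxydiene: C3 as ethyl enol ether with C2 methylene, Z C4=C5 (4Z,6R,7S,8S,10R) | C=C(OCC)/C(C)=C\[C@@H](OCc1ccc(OC)cc1)[C@H](C(=C)CO[Si](C)(C)C(C)(C)C)[C@@H](O[Si](C)(C)C(C)(C)C)C[C@@](C)(O[Si](CC)(CC)CC)C(=O)SCC1c2ccccc2-c2ccccc12 | intermediate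
26 | C2 bromomethyl C3 ketone with C1 fluorenylmethyl thioester (4Z,6R,7S,8S,10R) | BrCC(=O)/C(C)=C\[C@@H](OCc1ccc(OC)cc1)[C@H](C(=C)CO[Si](C)(C)C(C)(C)C)[C@@H](O[Si](C)(C)C(C)(C)C)C[C@@](C)(O[Si](CC)(CC)CC)C(=O)SCC1c2ccccc2-c2ccccc12 | intermediate
27 | C1 thioacid of the bromomethyl ketone, present as its DBU salt (4Z,6R,7S,8S,10R) | BrCC(=O)/C(C)=C\[C@@H](OCc1ccc(OC)cc1)[C@H](C(=C)CO[Si](C)(C)C(C)(C)C)[C@@H](O[Si](C)(C)C(C)(C)C)C[C@@](C)(O[Si](CC)(CC)CC)C(=O)S | intermediate
28 | eleven-membered keto thiolactone (ring C1, S, C2–C10): O6 PMB, O8 TBS, O10 TES, C7 bearing C(=CH2)CH2OTBS (4Z,6R,7S,8S,10R) | C=C(CO[Si](C)(C)C(C)(C)C)[C@@H]1[C@@H](O[Si](C)(C)C(C)(C)C)C[C@@](C)(O[Si](CC)(CC)CC)C(=O)SCC(=O)/C(C)=C\[C@H]1OCc2ccc(OC)cc2 | intermediate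
29 | thiirane alkoxide: ten-membered carbocycle with sulfur bridging C1 and C2, potassium alkoxide on C1 (C1 and C2 not defined) | C=C(CO[Si](C)(C)C(C)(C)C)[C@@H]1[C@@H](O[Si](C)(C)C(C)(C)C)C[C@@](C)(O[Si](CC)(CC)CC)C2([O-])SC2C(=O)/C(C)=C\[C@H]1OCc1ccc(OC)cc1.[K+] | intermediate
30 | ten-membered 1,3-diketone (C1 and C3 ketones, drawn as the diketo form), protecting groups as in 28 (4Z,6R,7S,8S,10R) | C=C(CO[Si](C)(C)C(C)(C)C)[C@@H]1[C@@H](O[Si](C)(C)C(C)(C)C)C[C@@](C)(O[Si](CC)(CC)CC)C(=O)CC(=O)/C(C)=C\[C@H]1OCc2ccc(OC)cc2 | intermediate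
31 | C10 hydroxy 1,3-diketone, O8 and O12 TBS, O6 PMB (4Z,6R,7S,8S,10R) | C=C(CO[Si](C)(C)C(C)(C)C)[C@@H]1[C@@H](O[Si](C)(C)C(C)(C)C)C[C@@](C)(O)C(=O)CC(=O)/C(C)=C\[C@H]1OCc2ccc(OC)cc2 | intermediate
32 | furanone bis-TBS ether: 3(2H)-furanone bridging C3 and C10, O8 and O12 TBS, O6 PMB (4Z,6R,7S,8S,10R) | C=C(CO[Si](C)(C)C(C)(C)C)[C@@H]1[C@@H](O[Si](C)(C)C(C)(C)C)C[C@@]2(C)OC(=CC2=O)/C(C)=C\[C@H]1OCc1ccc(OC)cc1 | intermediate
33 | furanone diol: C8 and C12 hydroxyls free, O6 PMB (4Z,6R,7R,8S,10R) | C=C(CO)[C@@H]1[C@@H](O)C[C@@]2(C)OC(=CC2=O)/C(C)=C\[C@H]1OCc1ccc(OC)cc1 | intermediate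
34 | hydroxy enal: C12 aldehyde, C8 hydroxyl, O6 PMB (4Z,6R,7R,8S,10R) | C=C(C=O)[C@@H]1[C@@H](O)C[C@@]2(C)OC(=CC2=O)/C(C)=C\[C@H]1OCc1ccc(OC)cc1 | intermediate
35 | 8,12-lactol, O6 PMB (4Z,6R,7R,8S,10R; C12 epimers) | C=C1C(O)O[C@H]2C[C@@]3(C)OC(=CC3=O)/C(C)=C\[C@@H](OCc4ccc(OC)cc4)[C@H]12 | intermediate
36 | 8,12-lactone with O6 PMB ether (4Z,6R,7R,8S,10R) | C=C1C(=O)O[C@H]2C[C@@]3(C)OC(=CC3=O)/C(C)=C\[C@@H](OCc4ccc(OC)cc4)[C@H]12 | intermediate
37 | 6-hydroxy furanone lactone, the 6-deacyl target (4Z,6R,7S,8S,10R) | C=C1C(=O)O[C@H]2C[C@@]3(C)OC(=CC3=O)/C(C)=C\[C@@H](O)[C@H]12 | intermediate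
38 | tiglic acid, (E)-2-methylbut-2-enoic acid | C/C=C(\C)C(=O)O | starting material
39 | tiglyl alcohol, (E)-2-methylbut-2-en-1-ol | C/C=C(\C)CO | intermediate
40 | [(2R,3R)-2,3-dimethyloxiran-2-yl]methanol | OC[C@@]1(C)O[C@@H]1C | intermediate
41 | (2S,3R)-2,3-dimethyloxirane-2-carboxylic acid | OC(=O)[C@@]1(C)O[C@@H]1C | intermediate
42 | mixed anhydride of 41 with 2,4,6-trichlorobenzoic acid | O=C(OC(=O)[C@@]1(C)O[C@@H]1C)c1c(Cl)cc(Cl)cc1Cl | intermediate
43 | CNP0258430.2 (4Z,6R,7R,8S,10R; ester 2S,3R) | C=C1C(=O)O[C@H]2C[C@@]3(C)OC(=CC3=O)/C(C)=C\[C@@H](OC(=O)[C@@]3(C)O[C@@H]3C)[C@H]12 | target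

## Step count and risk

Total steps: 29. Longest linear sequence: 23 (steps 1–4, 8–25 and 29); aldehyde 12 (steps 5–7) and acid 41 (steps 26–28) are made separately.

**Step 22 (key step).** The most likely failure is that enolisation succeeds but thiirane formation or sulfur transfer to phosphorus is slow at low temperature, and that on warming the Z enone isomerises or the acyl group shifts from sulfur to carbon without loss of sulfur. Fallback, forming the same C1–C2 bond without sulfur, from aldehyde 22: Stille coupling with tributyl(1-ethoxyvinyl)stannane gives the aldehyde enol ether F1, and NBS in wet THF gives the bromomethyl ketone aldehyde F2. SmI2 in THF at −78 °C under high dilution (intramolecular Reformatsky reaction) closes the ring to the ten-membered β-hydroxy ketone F3, and Dess–Martin oxidation returns to 30.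

**Step 8.** An open transition state may compete in the aqueous medium and erode the 7,8-anti selectivity, and the C8 hydroxyl may migrate the lactone before silylation. Fallback from bromide 7: B2pin2 with catalytic Pd2(dba)3 in THF gives the pinacol allylboronate F4. Heating F4 with aldehyde 12 in toluene (allylboration through a closed six-membered transition state, no free alkoxide) and mild hydrolysis returns to 14.

**Step 21.** Intermolecular S-alkylation (oligomers), alkylation of DBU by the bromoketone, and re-addition of the thiocarboxylate to dibenzofulvene can all compete with ring closure. Fallback, closing the ring at C3–C4 instead, from thioester 24: unmasking with DBU and intermolecular S-alkylation with bromoacetaldehyde gives the S-(2-oxoethyl) thioester F5. A Nozaki–Hiyama–Kishi reaction (CrCl2, catalytic NiCl2, high dilution) joins C4 of the Z alkenyl iodide to the aldehyde and gives the eleven-membered allylic alcohol F6; Dess–Martin oxidation returns to 28.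

**Step 16.** Oxidative desilylation of the neopentyl-type primary TES ether may be slow, and forcing it may cost the tertiary TES ether. Fallback from 21: PPTS in MeOH/CH2Cl2 at −10 °C cleaves the primary TES ether to the C1 alcohol F7, and Dess–Martin periodinane returns to 22.

**Step 29.** Acylation of the hindered C6 hydroxyl on the rigid tricycle may be slow, leaving time for DMAP to add to the methylene lactone. Fallback, esterifying before the lactone exists, from 32 (isolated after the PPTS stage of step 23): DDQ gives the 6-hydroxy bis-silyl ether F8, Yamaguchi esterification with 41 gives the ester F9, and HF·pyridine gives the ester diol F10. TEMPO/PhI(OAc)2 lactonisation then returns to 43.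

## Further compounds

F1 | step 22 | C1 aldehyde 2-ethoxydiene (4Z,6R,7S,8S,10R) | C=C(OCC)/C(C)=C\[C@@H](OCc1ccc(OC)cc1)[C@H](C(=C)CO[Si](C)(C)C(C)(C)C)[C@@H](O[Si](C)(C)C(C)(C)C)C[C@@](C)(O[Si](CC)(CC)CC)C=O
F2 | step 22 | C1 aldehyde C2 bromomethyl ketone (4Z,6R,7S,8S,10R) | BrCC(=O)/C(C)=C\[C@@H](OCc1ccc(OC)cc1)[C@H](C(=C)CO[Si](C)(C)C(C)(C)C)[C@@H](O[Si](C)(C)C(C)(C)C)C[C@@](C)(O[Si](CC)(CC)CC)C=O
F3 | step 22 | ten-membered C1 hydroxy C3 ketone (C1 epimers) | C=C(CO[Si](C)(C)C(C)(C)C)[C@@H]1[C@@H](O[Si](C)(C)C(C)(C)C)C[C@@](C)(O[Si](CC)(CC)CC)C(O)CC(=O)/C(C)=C\[C@H]1OCc2ccc(OC)cc2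
F4 | step 8 | pinacol allylboronate of the butenolide, [(2S)-5-oxo-4-[(4,4,5,5-tetramethyl-1,3,2-dioxaborolan-2-yl)methyl]-2,5-dihydrofuran-2-yl]methyl 2,2-dimethylpropanoate | CC1(C)OB(CC2=C[C@@H](COC(=O)C(C)(C)C)OC2=O)OC1(C)C
F5 | step 21 | C1 S-(2-oxoethyl) thioester of the (Z)-alkenyl iodide (4Z,6S,7S,8S,10R) | I/C(C)=C\[C@@H](OCc1ccc(OC)cc1)[C@H](C(=C)CO[Si](C)(C)C(C)(C)C)[C@@H](O[Si](C)(C)C(C)(C)C)C[C@@](C)(O[Si](CC)(CC)CC)C(=O)SCC=O
F6 | step 21 | eleven-membered thiolactone C3 allylic alcohol (C3 epimers) | C=C(CO[Si](C)(C)C(C)(C)C)[C@@H]1[C@@H](O[Si](C)(C)C(C)(C)C)C[C@@](C)(O[Si](CC)(CC)CC)C(=O)SCC(O)/C(C)=C\[C@H]1OCc2ccc(OC)cc2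
F7 | step 16 | C1 primary alcohol of the (Z)-alkenyl iodide (4Z,6S,7S,8S,10R) | I/C(C)=C\[C@@H](OCc1ccc(OC)cc1)[C@H](C(=C)CO[Si](C)(C)C(C)(C)C)[C@@H](O[Si](C)(C)C(C)(C)C)C[C@@](C)(O[Si](CC)(CC)CC)CO
F8 | step 29 | 6-hydroxy furanone bis-TBS ether | C=C(CO[Si](C)(C)C(C)(C)C)[C@@H]1[C@@H](O[Si](C)(C)C(C)(C)C)C[C@@]2(C)OC(=CC2=O)/C(C)=C\[C@H]1O
F9 | step 29 | furanone bis-TBS ether with O6 (2S,3R)-epoxy ester | C=C(CO[Si](C)(C)C(C)(C)C)[C@@H]1[C@@H](O[Si](C)(C)C(C)(C)C)C[C@@]2(C)OC(=CC2=O)/C(C)=C\[C@H]1OC(=O)[C@@]1(C)O[C@@H]1C
F10 | step 29 | furanone C8,C12-diol with O6 (2S,3R)-epoxy ester | C=C(CO)[C@@H]1[C@@H](O)C[C@@]2(C)OC(=CC2=O)/C(C)=C\[C@H]1OC(=O)[C@@]1(C)O[C@@H]1C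
A1 | alternative 1 | 6-hydroxy furanone lactone, identical with 37 | C=C1C(=O)O[C@H]2C[C@@]3(C)OC(=CC3=O)/C(C)=C\[C@@H](O)[C@H]12
A2 | alternative 1 | thirteen-membered bis-allylic ether (O between C6 and C13, C7=C11 butenolide) | O=C1O[C@H]2C[C@@]3(C)OC(=CC3=O)/C(C)=C\COCC1=C2
A3 | alternative 2 | 6-O-TBS furanone germacranolide | C=C1C(=O)O[C@H]2C[C@@]3(C)OC(=CC3=O)/C(C)=C\[C@@H](O[Si](C)(C)C(C)(C)C)[C@H]12
A4 | alternative 2 | lactone-fused cyclooctenone with O10 propynyl ether | C=C1C(=O)O[C@H]2C[C@@](C)(OC#CC)C(=O)/C=C\[C@@H](O[Si](C)(C)C(C)(C)C)[C@H]12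
A5 | alternative 3 | ten-membered furanone 8-hydroxy malonate | COC(=O)C(C(=O)OC)[C@@H]1[C@@H](O)C[C@@]2(C)OC(=CC2=O)/C(C)=C\[C@H]1O[Si](C)(C)C(C)(C)C
A6 | alternative 3 | C8 aldehyde with cyclopropanated siloxyfuran (C1, C9, C10 cyclopropane) | COC(=O)C(C(=O)OC)[C@H](C=O)[C@H](O[Si](C)(C)C(C)(C)C)/C=C(C)\C1=C[C@@]2(O[Si](C)(C)C)C[C@@]2(C)O1
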